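Count the partner, because it is conserved: at any moment each unit charged stands free, sits in the idle adduct, has become decomposed reagent, or has gone into product.

| setting | Saturday's | Monday's | Thursday's |
|---|---|---|---|
| starting material | 1.3 M | 1.3 M | 1.3 M |
| partner | 1.30 M | 2.00 M | 2.90 M |
| base | 0.130 M | 0.130 M | 0.130 M |
| time | 5.0 min | 5.0 min | 5.0 min |

    starting material + partner + by-product → product + 2 by-product (k1 = 0.270 M⁻² s⁻¹)
    starting material + partner → product + by-product (k2 = 5.17 × 10⁻⁴ M⁻¹ s⁻¹)
    base + by-product ⇌ salt, settled at all times (K3 = 1380 M⁻¹)
    partner → decomposed reagent (k4 = 0.00635 s⁻¹)
    partner + product ⇌ idle adduct, settled at all times (K5 = 2.29 M⁻¹)

- which of these there is most of at the end, counted by the starting material in it, Saturday's (starting material / product)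
- which of these there is most of at the end, counted by the starting material in it, Monday's (starting material / product)
- which of these there is most of at the end, counted by the starting material in it, Thursday's (starting material / product)
- the largest of these amounts at the end, in percent of the starting material charged, Saturday's
- the largest of these amounts at the end, in percent of the starting material charged, Monday's
- the largest of these amounts at the end, in percent of the starting material charged, Thursday's

- product is meant together with its idle adduct
- run time (Saturday's): 5.0 min

Call the second equation the plain step and the first the driven step. The base charge is the same in the three flasks, and equilibrium constant times base is 180 at the start of Saturday's, so free by-product stays low until the base is filled. Reckon that quiet stretch on the plain step. Hold starting material at its charge: each unit of by-product then costs one partner to the plain step and 9.45 to decay. Multiply by the base charge to get the toll 1.23 M, the partner that decay takes while the plain step fills the base. Assume the partner past the toll turns into product, up to the starting material charged. On Saturday's and Monday's that partner is less than the starting material, which in this reckoning makes partner the limiting reagent in these two flasks. The fraction of starting material left is then one minus charge-less-toll over its charge: 94.5% on Saturday's and 40.6% on Monday's. On Thursday's, charge less toll exceeds the starting material.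

Now reforge the weak link, the quiet stretch. The driven step does not wait for a full base. At filled fraction u, driven over plain is 0.378 times u/(1−u). Divide the toll by one plus that ratio at each u and integrate, which shrinks it by 0.657 to 0.807 M. Commit: 62.1% starting material left on Saturday's, 91.8% product on Monday's, 100% product on Thursday's.

The forecast, differing from me on the first two amounts, says starting material at 70%, product at 76% and product at 99.8%, since “the partner charge decides how much is left”. Saturday's flask gives starting material at 74.9%. Monday's flask gives product at 77.4%. Thursday's flask gives product at >99.9%.

On Thursday's at 0.636 min, partner's half-life by decay is 1.8 min against 18 min by the plain step, ten times shorter. Charge minus product reads 0.974 M on Saturday's and 0.993 M on Monday's, less than my first toll and more than the reforged one. Take Monday's reading to Thursday's flask with 1.7 M of partner: it promises 54.4% product, and that flask holds 56.1%.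

The constants used here are assumed, and the outcome is calculated.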